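# Proposed synthesis of 5'-hydroxy-3,5,7,2',4'-pentamethoxyflavone by a propargyl ether Claisen cascade

## Structural features

The target is a flavone: benzene ring A is fused through C4a–C8a to the 4-pyranone ring C (a 4H-chromen-4-one), and aryl ring B is attached to C2 by the single bond C2–C1'. The molecule is achiral and flat, so no stereocentres have to be set and none stand next to each other; any sp3 centre that a route passes through is transient. Six oxygen substituents sit on the fifteen-carbon skeleton: methoxy groups at C5 and C7 of ring A, at C3 of ring C (an enol ether) and at C2' and C4' of ring B, plus the only free hydroxyl at C5'. That hydroxyl is ortho to the 4'-methoxy and para to the 2'-methoxy group, so the free phenol is easily oxidized towards a quinone and should stay masked until the last step. The 5-methoxy group peri to the C4 carbonyl is stripped by Lewis acids such as BCl3 or AlCl3, and the pyranone opens in hot strong alkali. The real difficulty is the oxygen pattern and not the skeleton: one of six oxygens must stay unmethylated, and C3 must carry oxygen on a ring C flanked by the 5-methoxy group, where alkaline peroxide oxidation of the matching 2'-hydroxy-6'-methoxychalcone tends to give aurones instead of flavonols. The feature the key step exploits lies in ring A: O1 sits on C8a, and the two carbons ortho to it (the future C4a and C8) are equivalent unsubstituted CH carbons in a 3,5-dimethoxyphenyl ether, so a [3,3] shift starting at O1 can form C4–C4a with no regiochemical choice. Ring C is therefore built at the 2H-chromene oxidation level, and the C3 and C4 oxygens are added to its C3=C4 double bond afterwards.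

## Logic of the disconnections

**18 ⇒ 17.** The only bond cut is O5'–CH2Ph. The free hydroxyl is released last because it would not survive the methylation and the oxidations before it. With the benzyl group in place all six oxygens of 17 are ethers and need no differentiation. The forward hydrogenolysis must cleave a benzyl aryl ether without touching the C2=C3 double bond, the carbonyl group or the five methyl ethers.

**17 ⇒ 16.** The O3–CH3 bond is cut. C3 is the one position whose oxygen cannot come from a starting material in this plan, so it is introduced as a hydroxyl and then methylated. 16 is simpler because its C3 oxygen is the direct result of an oxidation. The forward alkylation must occur on the oxygen of the only acidic OH in 16, which no other free hydroxyl contests.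

**16 ⇒ 13.** No skeletal bond is cut; the C3 and C4 oxygen functions are taken back from the enolized 3,4-dione level to two secondary carbinols, and C2 regains its hydrogen. The reason is that 16 is the stable enol tautomer of 15, and 15 is what double oxidation of a vicinal diol gives by way of 14. The pyranone is thereby exchanged for a diol that an alkene can deliver. The forward oxidation must take both carbinols to carbonyls without cleaving C3–C4 and without acid, because the C4 carbinol of 13 is activated by the oxygens at C5, C7 and O1.

**13 ⇒ 12.** The C3–O and C4–O bonds are cut together. Both oxygens can be delivered in one step to the C3=C4 double bond, which leaves ring C free of oxygen substituents and makes 12 the plain product of a ring-forming step. The forward cis-dihydroxylation must select the styrene-type alkene over three electron-rich arenes; its facial selectivity is irrelevant, since C2, C3 and C4 all end up sp2.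

**12 ⇒ 8.** The C4–C4a bond is cut and the C2–C3–C4 unit is rewritten as a propargyl group on O1 (the O1–C2 bond is kept on paper; in the forward direction it is broken and re-formed). The cut is made here because ring A offers two equivalent ortho carbons, so the bond to carbon can be made by a sigmatropic shift from oxygen without any directing group. Ring C and the fusion of rings A and C disappear, and an open-chain ether of a symmetric phenol remains. The forward cascade must follow the concerted path and not heterolysis of the benzylic, propargylic C–O bond, which calls for neutral, acid-free heating.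

**8 ⇒ 6 + 7.** The ether bond between O1 and the future C2 is cut. It is the only link between the ring A half and the ring B half, and cutting it gives two pieces of similar size, of which 7 is commercial and symmetric. The forward step must alkylate 7 on oxygen and not on its very nucleophilic ring carbons, at a carbinol carbon that ionizes easily; a dehydrative coupling under neutral conditions at low temperature is chosen.

**6 ⇒ 4 + 5.** The bond between the carbinol carbon (future C2) and the alkyne carbon (future C3) is cut. A carbonyl addition makes it, and the three-carbon unit of ring C is reduced to an aldehyde carbon plus the two-carbon nucleophile 5. The forward addition needs only a buffered work-up to keep the sensitive carbinol intact.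

**4 ⇒ 2 ⇒ 1.** First the bond between C1' and the formyl carbon (future C2) is cut, then the O–CH2Ph bond. The position para to one methoxy group and ortho to the other is the most nucleophilic carbon of 2, so electrophilic formylation places the carbon where it is needed. Two simple steps lead back to commercial 1, which already holds the ring B oxygen pattern. The formylation must be regioselective for that carbon and must leave the benzyl ether alone.

## Other disconnections considered

**Alternative 1:** The cut takes C4–C4a and O1–C2 together, so ring C is made from A1 (benzene-1,3,5-triol) and the β-ketoester A2 (ethyl 3-[5-(benzyloxy)-2,4-dimethoxyphenyl]-2-methoxy-3-oxopropanoate). The forward key step is a Mentzer-type thermal condensation without solvent near 240–250 °C. The ester carbon acylates a ring carbon of A1 and a phenolic oxygen condenses with the ketone, which should give A3 (2-[5-(benzyloxy)-2,4-dimethoxyphenyl]-5,7-dihydroxy-3-methoxy-4H-chromen-4-one).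

- In its favour: C3 already carries its methoxy group and C4 its carbonyl oxygen, so no osmium reagent and no oxidation step are needed. The threefold symmetry of A1 settles ring A regiochemistry as cleanly as the symmetry of 7 does in the chosen plan.
- Against it here: the step is a pyrolysis in which A2 can undergo retro-Claisen cleavage or lose its ester group. The benzyl ether must endure about 250 °C, and the 2'-methoxy group crowds the ketone that has to condense. Condensation in the reverse orientation would give a 2-pyranone. A3 then needs exhaustive methylation, including the chelated 5-hydroxyl, before the benzyl group is removed.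
- Comparison: on structure the two plans are equal in using a symmetric ring A building block. On oxidation-state economy and step count the alternative is the better one (about seven steps from 1 against nine, and no late redox work). On mechanism the chosen plan is the more dependable, since its ring closure is a unimolecular pericyclic cascade at a lower temperature, whereas this one is a bimolecular double condensation of two sensitive partners in a melt.

**Alternative 2:** Three bonds are cut at once, C4a–C4, C4–C3 and O1–C2. Ring C is assembled from A4 (2-iodo-3,5-dimethoxyphenol), the ring B alkyne A5 (1-(benzyloxy)-5-ethynyl-2,4-dimethoxybenzene) and one carbonyl carbon supplied by the gas atmosphere. The forward key step is a carbonylative Sonogashira coupling under palladium–phosphine catalysis in a secondary amine. It is followed in the same flask by 6-endo addition of the phenol oxygen to the acyl alkyne, which should give A6 (2-[5-(benzyloxy)-2,4-dimethoxyphenyl]-5,7-dimethoxy-4H-chromen-4-one).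

- In its favour: mild catalytic conditions, the highest convergence of the four plans (three ring C bonds in one operation) and a stable flavone as the product. A5 lies one step from 4.
- Against it here: A6 has no oxygen at C3, so C3 would still have to be hydroxylated to reach 16, for instance by deprotonation at C3 and oxidation of a derived borate, or by epoxidation of the C2=C3 bond and isomerization. A4 requires iodination of 7 between the hydroxyl and a methoxy group, in competition with the para position. The doubly ortho-substituted, electron-rich iodide should add slowly to zerovalent palladium, which gives direct non-carbonylative coupling and closure to a furan ring a chance. A 5-exo closure of the acyl alkyne would lead to the aurone skeleton.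
- Comparison: the two plans are equal in that ring C arrives without its C3 oxygen and in relying on one toxic reagent each. The alternative is better in mildness and in the stability of its key product (A6 against the acid- and air-sensitive 12). The chosen plan is better in that ring A regiochemistry is automatic and in that adding two oxygens to the alkene of 12 is easier than oxidizing the C3–H bond of a flavone. Step counts are about the same.

**Alternative 3:** The cuts are C3–C4 and O1–C8a. The α-methoxy ketone A7 (1-[5-(benzyloxy)-2,4-dimethoxyphenyl]-2-methoxyethan-1-one) supplies ring B, C2 and C3, and the acid chloride A8 (2-bromo-4,6-dimethoxybenzoyl chloride) supplies ring A and C4. In the forward key step the lithium enolate of A7 is acylated on carbon by A8. The enol oxygen of the acylation product then replaces the bromine ortho to the acyl group in a copper-catalysed intramolecular O-arylation. This should give A9 (2-[5-(benzyloxy)-2,4-dimethoxyphenyl]-3,5,7-trimethoxy-4H-chromen-4-one), which is the same compound as 17.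

- In its favour: every oxygen is in place at its final oxidation level, ring A regiochemistry is fixed by the position of the bromine, and ring C is closed in one flask. A single hydrogenolysis would finish the synthesis.
- Against it here: the carbonyl group of A8 is flanked by bromine and a methoxy group, so C-acylation should be slow and O-acylation of the α-alkoxy enolate can compete. The congested acylation product is prone to retro-Claisen cleavage. The copper-mediated displacement must take place on an electron-rich, ortho-hindered aryl bromide. A7 and A8 are not commercial and each needs its own short sequence.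
- Comparison: the alternative is clearly better in step economy (a longest linear sequence of about five or six steps against nine) and in oxidation-state economy (no redox steps after the ring closure), and it is equal in the final deprotection. The chosen plan is better only in the character of its ring-forming step, which is intramolecular, metal-free and free of steric congestion, and in starting ring A from a cheap symmetric phenol without a halogen handle.

Key step: step 5

**Remarks on the chemistry**

- Compounds 6 and 8 to 15 are racemic. For 13 and 14 the SMILES shows one enantiomer of the racemate with the relative configuration stated in the name.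
- Organic compounds that form and react on in the flask carry numbers (3, 9, 10, 11, 14, 15). The magnesium alkoxide of 6 and catalyst-bound species are not counted separately.
- The connectivity of 8 and 12 was checked against 18 and needs no correction. The carbon that becomes C2 lies ortho and para to the two ring B methoxy groups and meta to the benzyloxy group, and C4a lies between O1 and the 5-methoxy group.
- The 5'-oxygen is kept as a benzyl ether. Being meta to the ether carbon of 8, it adds no resonance stabilization to a cation there. An acyl or sulfonyl group in its place would slow ionization only through a weak inductive effect and would put steps 3 and 8 at risk.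

## Route

Step 1
Reactants: 1 2,4-dimethoxyphenol
Product: 2 1-(benzyloxy)-2,4-dimethoxybenzene
Conditions: BnBr, K2CO3, DMF, rt
Reagents that add atoms: benzyl bromide, BrCc1ccccc1
Why: Williamson ether synthesis: the phenoxide formed by K2CO3 displaces bromide from benzyl bromide in an SN2 reaction; 1 has a single hydroxyl, so no selectivity question arises.

Step 2
Reactants: 2 1-(benzyloxy)-2,4-dimethoxybenzene
Product: 4 5-(benzyloxy)-2,4-dimethoxybenzaldehyde, via aryl iminium chloride 3 (not isolated)
Conditions: POCl3, DMF, 0 °C to 60 °C; then ice-water
Reagents that add atoms: N,N-dimethylformamide, CN(C)C=O; water, O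
Why: Vilsmeier–Haack formylation: the chloroiminium ion attacks C5 of 2, the carbon para to the 2-methoxy and ortho to the 4-methoxy group, because C3 is shielded between two methoxy groups and C6 is activated by the benzyloxy group alone; hydrolysis of iminium salt 3 on work-up gives the aldehyde, and a benzyl aryl ether is stable to POCl3/DMF.

Step 3
Reactants: 4 5-(benzyloxy)-2,4-dimethoxybenzaldehyde; 5 ethynylmagnesium bromide
Product: 6 racemic 1-[5-(benzyloxy)-2,4-dimethoxyphenyl]prop-2-yn-1-ol
Conditions: HC≡CMgBr (0.5 M in THF), THF, −20 °C to 0 °C; then sat. aq. NH4Cl
Reagents that add atoms: none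
Why: 1,2-Addition of an alkynyl Grignard reagent to an aromatic aldehyde; the new carbinol centre has no controlling element and forms racemic, which is acceptable because it is lost later; the buffered quench protects the acid-sensitive benzylic, propargylic alcohol.

Step 4
Reactants: 6 racemic 1-[5-(benzyloxy)-2,4-dimethoxyphenyl]prop-2-yn-1-ol; 7 3,5-dimethoxyphenol
Product: 8 racemic 1-(benzyloxy)-5-[1-(3,5-dimethoxyphenoxy)prop-2-yn-1-yl]-2,4-dimethoxybenzene
Conditions: PPh3, DIAD, toluene/THF, −20 °C to rt
Reagents that add atoms: none
Why: Mitsunobu etherification: the alcohol is activated as its oxyphosphonium ion under neutral conditions and the phenoxide of 7 (acidic enough to protonate the betaine) displaces phosphine oxide at the propargylic carbon; low temperature and a low-polarity medium keep the ion pair tight, which favours attack through oxygen at the propargylic carbon, and the configuration is of no concern because 6 is racemic.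

Step 5
Reactants: 8 racemic 1-(benzyloxy)-5-[1-(3,5-dimethoxyphenoxy)prop-2-yn-1-yl]-2,4-dimethoxybenzene
Product: 12 racemic 2-[5-(benzyloxy)-2,4-dimethoxyphenyl]-5,7-dimethoxy-2H-chromene, via allenyl cyclohexadienone 9 (not isolated), via ortho-allenylphenol 10 (not isolated), via ortho-quinone methide 11 (not isolated)
Conditions: PhNEt2 (degassed), 185–195 °C, Ar; amine removed under vacuum, no acid wash
Reagents that add atoms: none
Why: Thermal aryl propargyl ether Claisen rearrangement, the classical entry to 2H-chromenes: a concerted suprafacial [3,3] shift through a six-membered cyclic transition state breaks O1–C2 and forms C4–C4a, giving allenyl dienone 9. Tautomerization re-aromatizes ring A to allenylphenol 10, a 1,5-hydrogen shift from the phenolic O–H to the central allene carbon gives the cis-oxatriene (ortho-quinone methide) 11, and a thermally allowed disrotatory oxa-6π electrocyclization re-forms O1–C2 and closes ring C; this is the one ring formed, and its mode of closure is pericyclic (6π electrocyclic), not a polar cyclization. The closest known reaction type is the conversion of aryl propargyl ethers into 2H-chromenes in hot N,N-diethylaniline, including 1-aryl-substituted ethers that give flav-3-enes. No lasting stereocentre is created: C2 is already sp3 in 8, its configuration is lost in planar 11 and returns racemic, which is immaterial because C2 becomes sp2 in step 7. Regioselectivity needs no control, because the two carbons ortho to the ether oxygen of the 3,5-dimethoxyphenyl ring are equivalent unsubstituted CH carbons, each flanked by a methoxy group, so either leads to the 5,7-dimethoxy pattern. The selectivity that must be won is the concerted shift over heterolysis of the benzylic, propargylic C–O bond (ring B carries methoxy groups ortho and para to it); the low-polarity basic amine solvent, acid-free glassware and the absence of Lewis acids disfavour ion-pair formation, while the electron-rich migration terminus and the aryl group on the propargylic carbon lower the barrier of the [3,3] shift. Closure of 10 to a furan (5-exo attack of the phenol oxygen on the allene) needs fluoride or strong base and should not compete here.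

Step 6
Reactants: 12 racemic 2-[5-(benzyloxy)-2,4-dimethoxyphenyl]-5,7-dimethoxy-2H-chromene
Product: 13 racemic (2R*,3S*,4S*)-2-[5-(benzyloxy)-2,4-dimethoxyphenyl]-5,7-dimethoxy-3,4-dihydro-2H-chromene-3,4-diol
Conditions: OsO4 (2 mol %), NMO, NaHCO3, acetone/H2O, 0 °C to rt; then aq. Na2SO3
Reagents that add atoms: N-methylmorpholine N-oxide, C[N+]1([O-])CCOCC1; water, O; osmium tetroxide (catalytic oxygen carrier), O=[Os](=O)(=O)=O
Why: Upjohn dihydroxylation: OsO4 adds in a [3+2] sense to the electron-rich cis-disubstituted C3=C4 double bond from the face opposite to the C2 aryl group, so both hydroxyls should come out trans to it (2,3-trans-3,4-cis, substrate control); arenes, ethers and the benzyl group are inert, and the bicarbonate buffer guards the ionizable C4 carbinol.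

Step 7
Reactants: 13 racemic (2R*,3S*,4S*)-2-[5-(benzyloxy)-2,4-dimethoxyphenyl]-5,7-dimethoxy-3,4-dihydro-2H-chromene-3,4-diol
Product: 16 2-[5-(benzyloxy)-2,4-dimethoxyphenyl]-3-hydroxy-5,7-dimethoxy-4H-chromen-4-one, via trans-3-hydroxyflavanone 14 (not isolated), via chromane-3,4-dione 15 (not isolated)
Conditions: IBX (3 equiv), DMSO, rt to 40 °C
Reagents that add atoms: none
Why: IBX oxidation of a vicinal diol to the 1,2-dione without C–C cleavage: the benzylic C4 carbinol should go first (14), then the acyloin hydroxyl at C3 (15); 15 tautomerizes by loss of the C2 hydrogen to the conjugated, hydrogen-bonded 3-hydroxy-4-pyranone 16, which removes all three stereocentres.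

Step 8
Reactants: 16 2-[5-(benzyloxy)-2,4-dimethoxyphenyl]-3-hydroxy-5,7-dimethoxy-4H-chromen-4-one
Product: 17 2-[5-(benzyloxy)-2,4-dimethoxyphenyl]-3,5,7-trimethoxy-4H-chromen-4-one
Conditions: MeI, K2CO3, acetone, reflux
Reagents that add atoms: iodomethane, CI
Why: O-Alkylation of the flavonol 3-hydroxyl, the only acidic OH in 16: K2CO3 forms the enolate-like anion, which is methylated on oxygen by SN2 attack on iodomethane, as is usual for 3-hydroxyflavones.

Step 9
Reactants: 17 2-[5-(benzyloxy)-2,4-dimethoxyphenyl]-3,5,7-trimethoxy-4H-chromen-4-one
Product: 18 2-(5-hydroxy-2,4-dimethoxyphenyl)-3,5,7-trimethoxy-4H-chromen-4-one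
Conditions: H2 (1 atm), 10% Pd/C, EtOAc/MeOH, rt
Reagents that add atoms: none
Why: Catalytic hydrogenolysis of a benzyl aryl ether; the tetrasubstituted C2=C3 double bond of the pyranone, the carbonyl group and the methyl ethers should not be reduced at 1 atm and room temperature, so only the 5'-hydroxyl is set free.

## Compound list

1 | 2,4-dimethoxyphenol | COc1ccc(O)c(OC)c1 | starting material
2 | 1-(benzyloxy)-2,4-dimethoxybenzene | COc1ccc(OCc2ccccc2)c(OC)c1 | intermediate
3 | N-{[5-(benzyloxy)-2,4-dimethoxyphenyl]methylidene}-N-methylmethanaminium chloride (aryl iminium chloride, not isolated) | C[N+](C)=Cc1cc(OCc2ccccc2)c(OC)cc1OC.[Cl-] | intermediate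
4 | 5-(benzyloxy)-2,4-dimethoxybenzaldehyde | COc1cc(OC)c(OCc2ccccc2)cc1C=O | intermediate
5 | ethynylmagnesium bromide | C#C[Mg]Br | starting material
6 | racemic 1-[5-(benzyloxy)-2,4-dimethoxyphenyl]prop-2-yn-1-ol | C#CC(O)c1cc(OCc2ccccc2)c(OC)cc1OC | intermediate
7 | 3,5-dimethoxyphenol | COc1cc(O)cc(OC)c1 | starting material
8 | racemic 1-(benzyloxy)-5-[1-(3,5-dimethoxyphenoxy)prop-2-yn-1-yl]-2,4-dimethoxybenzene | C#CC(Oc1cc(OC)cc(OC)c1)c1cc(OCc2ccccc2)c(OC)cc1OC | intermediate
9 | 6-{3-[5-(benzyloxy)-2,4-dimethoxyphenyl]propa-1,2-dien-1-yl}-3,5-dimethoxycyclohexa-2,4-dien-1-one (racemic mixture of diastereomers, not isolated) | O=C1C=C(OC)C=C(OC)C1C=C=Cc1cc(OCc2ccccc2)c(OC)cc1OC | intermediate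
10 | racemic 2-{3-[5-(benzyloxy)-2,4-dimethoxyphenyl]propa-1,2-dien-1-yl}-3,5-dimethoxyphenol (axially chiral allene, not isolated) | Oc1cc(OC)cc(OC)c1C=C=Cc1cc(OCc2ccccc2)c(OC)cc1OC | intermediate
11 | (6Z)-6-{3-[5-(benzyloxy)-2,4-dimethoxyphenyl]prop-2-en-1-ylidene}-3,5-dimethoxycyclohexa-2,4-dien-1-one (ortho-quinone methide, vinyl group syn to the ring carbonyl, geometry of the distal alkene not fixed, not isolated) | O=C1C=C(OC)C=C(OC)/C1=C/C=Cc1cc(OCc2ccccc2)c(OC)cc1OC | intermediate
12 | racemic 2-[5-(benzyloxy)-2,4-dimethoxyphenyl]-5,7-dimethoxy-2H-chromene | COc1cc(OC)c2C=CC(c3cc(OCc4ccccc4)c(OC)cc3OC)Oc2c1 | intermediate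
13 | racemic (2R*,3S*,4S*)-2-[5-(benzyloxy)-2,4-dimethoxyphenyl]-5,7-dimethoxy-3,4-dihydro-2H-chromene-3,4-diol (2,3-trans-3,4-cis, one enantiomer drawn) | COc1cc(OC)c(OCc2ccccc2)cc1[C@H]1Oc2cc(OC)cc(OC)c2[C@H](O)[C@@H]1O | intermediate
14 | racemic (2R*,3R*)-2-[5-(benzyloxy)-2,4-dimethoxyphenyl]-3-hydroxy-5,7-dimethoxy-2,3-dihydro-4H-chromen-4-one (2,3-trans, one enantiomer drawn, not isolated) | COc1cc(OC)c(OCc2ccccc2)cc1[C@H]1Oc2cc(OC)cc(OC)c2C(=O)[C@@H]1O | intermediate
15 | racemic 2-[5-(benzyloxy)-2,4-dimethoxyphenyl]-5,7-dimethoxy-2H-chromene-3,4-dione (not isolated) | COc1cc(OC)c2c(c1)OC(c1cc(OCc3ccccc3)c(OC)cc1OC)C(=O)C2=O | intermediate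
16 | 2-[5-(benzyloxy)-2,4-dimethoxyphenyl]-3-hydroxy-5,7-dimethoxy-4H-chromen-4-one | COc1cc(OC)c2c(=O)c(O)c(-c3cc(OCc4ccccc4)c(OC)cc3OC)oc2c1 | intermediate
17 | 2-[5-(benzyloxy)-2,4-dimethoxyphenyl]-3,5,7-trimethoxy-4H-chromen-4-one | COc1cc(OC)c2c(=O)c(OC)c(-c3cc(OCc4ccccc4)c(OC)cc3OC)oc2c1 | intermediate
18 | 2-(5-hydroxy-2,4-dimethoxyphenyl)-3,5,7-trimethoxy-4H-chromen-4-one (5'-hydroxy-3,5,7,2',4'-pentamethoxyflavone) | COc1cc(OC)c2c(=O)c(OC)c(-c3cc(O)c(OC)cc3OC)oc2c1 | target

## Step count and least certain steps

Total step count: 9 (steps 1 to 9). Longest linear sequence: 9 steps, from 1 to 18; 5 and 7 are commercial and enter at steps 3 and 4.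

**Step 5 (key step).** The process most likely to interfere is heterolysis of the benzylic, propargylic C–O bond of 8 ahead of the concerted shift. The resulting ion pair would recombine at ring carbons without the allene relay. The flavene could also be lost by acid-catalysed ring opening and oxidation while the high-boiling amine is removed. The cause is that ring B carries methoxy groups ortho and para to the ether carbon and the leaving group is a phenoxide, while 12 is an electron-rich cyclic enol-ether-like styrene. Fallback, from 4 and rejoining at 12 without any propargyl ether: Claisen–Schmidt condensation of 4 with commercial 1-(2-hydroxy-4,6-dimethoxyphenyl)ethan-1-one (KOH, EtOH, rt) should give the chalcone (E)-3-[5-(benzyloxy)-2,4-dimethoxyphenyl]-1-(2-hydroxy-4,6-dimethoxyphenyl)prop-2-en-1-one F1. 1,2-Reduction with NaBH4 (THF/i-PrOH) should give the allylic alcohol racemic (E)-3-[5-(benzyloxy)-2,4-dimethoxyphenyl]-1-(2-hydroxy-4,6-dimethoxyphenyl)prop-2-en-1-ol F2. On mild acidification (AcOH) F2 loses water to the same ortho-quinone methide 11 and closes to 12. This is the classical borohydride route from 2'-hydroxychalcones to flav-3-enes; it gives up the [3,3] shift but keeps the electrocyclization.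

**Step 4.** The likely failure is ionization of the activated oxyphosphonium intermediate. The propargylic cation would then be captured at a ring carbon of the phenoxide (C-alkylation), at the alkyne terminus (allenyl ether) or by the hydrazide anion. The cause is that the 2,4-dimethoxyaryl group and the alkyne both stabilize the cation and that 7 is a phloroglucinol-type carbon nucleophile. Fallback, from 6 and rejoining at 8: acylation of 6 with methyl chloroformate (pyridine, CH2Cl2, 0 °C) should give racemic 1-[5-(benzyloxy)-2,4-dimethoxyphenyl]prop-2-yn-1-yl methyl carbonate F3. This is coupled with 7 by copper-catalysed propargylic etherification (CuCl2·2H2O cat., DBU, MeCN, −5 °C), a known route to aryl propargyl ethers. The terminal alkyne forms a copper acetylide, loss of the carbonate gives a copper allenylidene, and the pre-formed phenoxide attacks the γ-carbon (the former carbinol carbon) through oxygen, regenerating the terminal alkyne of 8.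

**Step 7.** The likely failures are stalling after the first oxidation (at the ketol stage), oxidative cleavage of the C3–C4 bond of the cis-diol, or ionization at C4 in the weakly acidic medium. The cause is that two different carbinols must be oxidized by one reagent and that the C4 carbinol is strongly activated. Fallback, from 13 and rejoining at 16, in two separate, mechanistically distinct oxidations: activated MnO2 (CH2Cl2, rt) should oxidize only the benzylic C4 carbinol, so that 14 is isolated. The acyloin is then dehydrogenated with catalytic Cu(OAc)2 in pyridine/MeOH under air (50 °C), giving 15 and by tautomerization 16. This fallback makes no compound outside the list (F0).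

**Step 6.** The likely failure is loss of the diol by ionization of its C4 hydroxyl during reaction, work-up or chromatography, followed by self-condensation with the electron-rich rings. The cause is that the C4 carbinol of 13 is stabilized as a cation by the oxygens at C5, C7 and O1. Fallback, from 12 and rejoining at 14, avoiding the free diol: epoxidation with dimethyldioxirane (acetone, −40 °C) should give racemic 2,3-trans-2-[5-(benzyloxy)-2,4-dimethoxyphenyl]-3,4-epoxy-5,7-dimethoxy-3,4-dihydro-2H-chromene F4 (epoxide oxygen anti to the C2 aryl group), which is not isolated. Addition of DMSO and warming to rt should open the epoxide at the benzylic C4 in a Kornblum-type oxidation (alkoxysulfonium ion, loss of dimethyl sulfide) to give ketol 14. 14 is then oxidized to 16 under the conditions of step 7 or of its fallback.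

## Further compounds

F1 | step 5 | (E)-3-[5-(benzyloxy)-2,4-dimethoxyphenyl]-1-(2-hydroxy-4,6-dimethoxyphenyl)prop-2-en-1-one | COc1cc(O)c(C(=O)/C=C/c2cc(OCc3ccccc3)c(OC)cc2OC)c(OC)c1
F2 | step 5 | racemic (E)-3-[5-(benzyloxy)-2,4-dimethoxyphenyl]-1-(2-hydroxy-4,6-dimethoxyphenyl)prop-2-en-1-ol | COc1cc(O)c(C(O)/C=C/c2cc(OCc3ccccc3)c(OC)cc2OC)c(OC)c1
F3 | step 4 | racemic 1-[5-(benzyloxy)-2,4-dimethoxyphenyl]prop-2-yn-1-yl methyl carbonate | C#CC(OC(=O)OC)c1cc(OCc2ccccc2)c(OC)cc1OC
F0 | step 7 | none | none
F4 | step 6 | racemic 2,3-trans-2-[5-(benzyloxy)-2,4-dimethoxyphenyl]-3,4-epoxy-5,7-dimethoxy-3,4-dihydro-2H-chromene (one enantiomer drawn) | COc1cc(OC)c(OCc2ccccc2)cc1[C@H]1Oc2cc(OC)cc(OC)c2[C@@H]2O[C@H]12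
A1 | alternative 1 | benzene-1,3,5-triol (phloroglucinol) | Oc1cc(O)cc(O)c1
A2 | alternative 1 | ethyl 3-[5-(benzyloxy)-2,4-dimethoxyphenyl]-2-methoxy-3-oxopropanoate (racemic) | CCOC(=O)C(OC)C(=O)c1cc(OCc2ccccc2)c(OC)cc1OC
A3 | alternative 1 | 2-[5-(benzyloxy)-2,4-dimethoxyphenyl]-5,7-dihydroxy-3-methoxy-4H-chromen-4-one | COc1c(-c2cc(OCc3ccccc3)c(OC)cc2OC)oc2cc(O)cc(O)c2c1=O
A4 | alternative 2 | 2-iodo-3,5-dimethoxyphenol | COc1cc(O)c(I)c(OC)c1
A5 | alternative 2 | 1-(benzyloxy)-5-ethynyl-2,4-dimethoxybenzene | C#Cc1cc(OCc2ccccc2)c(OC)cc1OC
A6 | alternative 2 | 2-[5-(benzyloxy)-2,4-dimethoxyphenyl]-5,7-dimethoxy-4H-chromen-4-one | COc1cc(OC)c2c(=O)cc(-c3cc(OCc4ccccc4)c(OC)cc3OC)oc2c1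
A7 | alternative 3 | 1-[5-(benzyloxy)-2,4-dimethoxyphenyl]-2-methoxyethan-1-one | COCC(=O)c1cc(OCc2ccccc2)c(OC)cc1OC
A8 | alternative 3 | 2-bromo-4,6-dimethoxybenzoyl chloride | COc1cc(Br)c(C(Cl)=O)c(OC)c1
A9 | alternative 3 | 2-[5-(benzyloxy)-2,4-dimethoxyphenyl]-3,5,7-trimethoxy-4H-chromen-4-one (identical with 17) | COc1cc(OC)c2c(=O)c(OC)c(-c3cc(OCc4ccccc4)c(OC)cc3OC)oc2c1
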